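**Plan**
- Retrosynthesis: cut the aryl ester C–O bond, then take C4–OH back to C4=O and remove the C5=C6/C6-methyl unit to leave a plain cycloheptanone. Next cut the C3a–C8a bond of the cyclopentane and re-attach C8a to C4 (retro-semipinacol), which gives a cis-fused decalin-1,2,8a-triol 1-mesylate. Finally cut C2–iPr (carbonyl addition), C1–C8a (aldol) and C4–C4a (Michael).
- Forward: the cyclohexanone (future seven-membered ring) receives the side chain by Michael addition, and an aldol closes six-membered ring A. One 1,2-shift then contracts ring A to the cyclopentane and expands ring B to the cycloheptanone. The enone, C6 methyl, C4 carbinol and ester follow.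
- Enabling feature: C3a lies between the carbinol C3 and the oxygenated C4, and C4 is flanked by the quaternary C8a (a C3–OH/C4=O aldol retron). With C8a still on a hydroxylated C4 and a leaving group on C3a, C8a can shift from C4 to C3a.
- Stereochemistry: the quaternary centre comes from the auxiliary-controlled Michael addition, and the C8a–OH/C1–O cis relation from the equilibrating aldol. The C2 carbinol is set by equatorial attack, C3a by inversion in the shift, and C4 by hydroxyl-directed hydride delivery.

Key step: step 7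

Remark: 5–7 compounds carry azulene numbering (C3 carbinol, C3a ring-fusion CH, C4 oxygenated, C8a quaternary); 6–6 compounds carry naphthalene numbering (C1–C4, C4a, C5–C8, C8a). β is the face of the angular methyl group. Compounds 1 and 17 are taken as catalogue compounds.

**Step 1**
Reactants: 1 2-(benzyloxy)-N-methoxy-N-methylacetamide
Product: 2 1-(benzyloxy)but-3-en-2-one
Conditions: CH2=CHMgBr, THF, −78 to 0 °C; inverse quench into cold 1 M HCl
Reagents that add atoms: vinylmagnesium bromide, C=C[Mg]Br
Why: Weinreb ketone synthesis; the chelated tetrahedral intermediate prevents over-addition and the acidic quench keeps the released amine from adding to the enone.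

**Step 2**
Reactants: 3 2-methylcyclohexanone (racemic), 4 (R)-1-phenylethylamine, 2 1-(benzyloxy)but-3-en-2-one
Product: 7 (S)-2-[4-(benzyloxy)-3-oxobutyl]-2-methylcyclohexan-1-one, via ketimine 5 (not isolated), via adduct ketimine 6 (not isolated)
Conditions: (i) 4, TsOH (cat.), PhMe, reflux, Dean–Stark; (ii) 2, THF, 25 °C; (iii) 20% aq AcOH, 25 °C
Reagents that add atoms: water, O
Why: Deracemising Michael addition of a chiral ketimine (d'Angelo type): the more substituted secondary enamine tautomer adds to the enone through a compact aza-ene-like transition state on the face away from the phenyl group, so the (R)-auxiliary should set the (S)-quaternary centre while the original C2 stereocentre is erased.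

**Step 3**
Reactants: 7 (S)-2-[4-(benzyloxy)-3-oxobutyl]-2-methylcyclohexan-1-one
Product: 8 cis-fused ketol 1β-(benzyloxy)-8aβ-hydroxy-4aβ-methyldecalin-2-one
Conditions: NaOEt (0.2 equiv), EtOH, −10 °C
Reagents that add atoms: none
Why: Intramolecular aldol addition (Robinson annulation stopped at the ketol) of the α-alkoxy methylene onto the ring ketone; under reversible conditions the cis-fused ketol should form with the hydroxyl axial and the methyl and benzyloxy groups equatorial on ring A, which sets C8a and C1 relative to C4a.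

**Step 4**
Reactants: 8 cis-fused ketol
Product: 9 1β-(benzyloxy)-2α-isopropyl-4aβ-methyldecalin-2β,8aβ-diol
Conditions: i-PrMgCl (3.5 equiv), anhydrous CeCl3, THF, −78 to 0 °C
Reagents that add atoms: isopropylmagnesium chloride, CC(C)[Mg]Cl
Why: Organocerium 1,2-addition (Imamoto conditions suppress enolisation, β-hydride reduction and retro-aldol); the axial 8a-oxygen blocks axial approach, so isopropyl should enter equatorially (α) and leave the new hydroxyl axial (β).

**Step 5**
Reactants: 9 benzyl ether diol
Product: 10 2α-isopropyl-4aβ-methyldecalin-1β,2β,8aβ-triol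
Conditions: H2 (1 atm), 10% Pd/C, EtOH, 25 °C
Reagents that add atoms: none
Why: Hydrogenolysis of the benzyl ether; no other reducible group is present.

**Step 6**
Reactants: 10 triol
Product: 11 2β,8aβ-dihydroxy-2α-isopropyl-4aβ-methyldecalin-1β-yl methanesulfonate
Conditions: MsCl (1.2 equiv), Et3N, CH2Cl2, −20 to 0 °C
Reagents that add atoms: methanesulfonyl chloride, CS(=O)(=O)Cl
Why: Sulfonylation (via sulfene) of the only secondary hydroxyl; the two tertiary hydroxyls should not react at low temperature and their cis (gauche) relation to the mesylate prevents epoxide closure.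

**Step 7**
Reactants: 11 triol monomesylate
Product: 12 trans-fused 3β-hydroxy-3α-isopropyl-8aβ-methyl-3aα-H-octahydroazulen-4(1H)-one
Conditions: Et2AlCl (3 equiv), CH2Cl2, −78 to 0 °C; aq Rochelle salt
Reagents that add atoms: none
Why: Organoaluminium-promoted semipinacol (pinacol-type) rearrangement of a β-hydroxy mesylate: the C8a oxygen pushes the C8a–C4a σ-bond, which is antiperiplanar to the equatorial C1–OMs bond in the only accessible chair (isopropyl and methyl equatorial), onto C1 as the mesylate leaves. The closest known reaction type is the rearrangement of decalin-1,8a-diol 1-sulfonates to hydroazulenones under basic or Et2AlCl (Tsuchihashi–Suzuki) conditions. Both new rings arise from the same suprafacial 1,2-alkyl shift and not from a ring-closing attack in the Baldwin sense: ring A loses C8a and closes as the cyclopentane through the new C1–C4a bond, while ring B takes up C1 and becomes the cycloheptanone. The only new stereocentre, C3a, should come from inversion at C1 (β-mesylate gives α-H, hence the trans ring fusion); the migrating quaternary carbon keeps its configuration and the C2 carbinol is untouched. The step needs migration of C4a (pushed by O–C8a) in preference to C3 (pushed by O–C2), both bonds being antiperiplanar to C1–O; this rests on the much better migrating ability of the fully substituted C4a over the methylene C3 under Lewis-acidic, cation-like conditions and on the weaker, congested C4a–C8a bond, and the cis relation of both hydroxyls to the mesylate excludes epoxide formation.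

**Step 8**
Reactants: 12 hydroxy ketone
Product: 13 3β-hydroxy-3α-isopropyl-8aβ-methyl-2,3,3a,7,8,8a-hexahydroazulen-4(1H)-one (C5=C6 enone)
Conditions: IBX (1.5 equiv), 4-methoxypyridine N-oxide, DMSO, 25 °C
Reagents that add atoms: none
Why: IBX-mediated α,β-dehydrogenation of a ketone (Nicolaou); only the C5/C6 side has a β-hydrogen (C3 and C8a are fully substituted), so the regiochemistry is fixed, and the neutral conditions should spare the aldol unit.

**Step 9**
Reactants: 13 enone
Product: 14 3β-hydroxy-3α-isopropyl-6,8aβ-dimethyloctahydroazulen-4(1H)-one (C6 epimers)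
Conditions: MeMgBr (3 equiv), CuI (10 mol%), THF, −30 °C; aq NH4Cl
Reagents that add atoms: methylmagnesium bromide, C[Mg]Br
Why: Copper-catalysed conjugate addition of the Grignard reagent to the cycloheptenone; the first equivalent is consumed by the hydroxyl, and the new C6 centre (either epimer) is erased in step 10.

**Step 10**
Reactants: 14 β-methyl ketone
Product: 15 3β-hydroxy-3α-isopropyl-6,8aβ-dimethyl-2,3,3a,7,8,8a-hexahydroazulen-4(1H)-one
Conditions: IBX (1.5 equiv), 4-methoxypyridine N-oxide, DMSO, 25 °C
Reagents that add atoms: none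
Why: Second IBX dehydrogenation, again possible only across C5–C6, should give the β-methyl enone.

**Step 11**
Reactants: 15 hydroxy enone
Product: 16 3α-isopropyl-6,8aβ-dimethyl-1,2,3,3a,4,7,8,8a-octahydroazulene-3β,4α-diol
Conditions: Me4NBH(OAc)3, MeCN/AcOH (1:1), −20 °C
Reagents that add atoms: none
Why: Evans–Saksena reduction: acetoxy exchange binds boron to the 3β-hydroxyl and hydride is delivered intramolecularly to the β face of C4 (1,2-reduction), which should give the 3,4-anti diol with 4α-OH.

**Step 12**
Reactants: 16 diol, 17 4-acetoxybenzoyl chloride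
Product: 18 4α-O-(4-acetoxybenzoyl) ester of diol 16
Conditions: pyridine, DMAP (cat.), CH2Cl2, 0 to 25 °C
Reagents that add atoms: none
Why: DMAP-catalysed acylation; the secondary allylic hydroxyl should react while the hindered tertiary one does not, and the configuration at C4 is retained.

**Step 13**
Reactants: 18 acetoxybenzoate
Product: 19 target, the 4α-O-(4-hydroxybenzoyl) ester of diol 16
Conditions: pyrrolidine (1.5 equiv), CH2Cl2, 0 °C
Reagents that add atoms: none
Why: Aminolysis of the activated aryl acetate; the hindered, electron-rich benzoate should stay intact.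

**Compound list**
1 | 2-(benzyloxy)-N-methoxy-N-methylacetamide | CON(C)C(=O)COCc1ccccc1 | starting material
2 | 1-(benzyloxy)but-3-en-2-one | C=CC(=O)COCc1ccccc1 | intermediate
3 | 2-methylcyclohexanone (racemic) | CC1CCCCC1=O | starting material
4 | (R)-1-phenylethylamine | C[C@@H](N)c1ccccc1 | starting material
5 | ketimine of 3 with 4 | CC1CCCCC1=N[C@H](C)c1ccccc1 | intermediate
6 | adduct ketimine (Michael adduct, quaternary centre S) | O=C(COCc1ccccc1)CC[C@]1(C)CCCCC1=N[C@H](C)c1ccccc1 | intermediate
7 | (S)-2-[4-(benzyloxy)-3-oxobutyl]-2-methylcyclohexan-1-one | O=C(COCc1ccccc1)CC[C@]1(C)CCCCC1=O | intermediate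
8 | 1β-(benzyloxy)-8aβ-hydroxy-4aβ-methyldecalin-2-one (cis-fused) | C1C[C@]2(O)[C@@H](OCc3ccccc3)C(=O)CC[C@]2(C)CC1 | intermediate
9 | 1β-(benzyloxy)-2α-isopropyl-4aβ-methyldecalin-2β,8aβ-diol | C1C[C@]2(O)[C@@H](OCc3ccccc3)[C@](O)(C(C)C)CC[C@]2(C)CC1 | intermediate
10 | 2α-isopropyl-4aβ-methyldecalin-1β,2β,8aβ-triol | C1C[C@]2(O)[C@@H](O)[C@](O)(C(C)C)CC[C@]2(C)CC1 | intermediate
11 | 2β,8aβ-dihydroxy-2α-isopropyl-4aβ-methyldecalin-1β-yl methanesulfonate | C1C[C@]2(O)[C@@H](OS(C)(=O)=O)[C@](O)(C(C)C)CC[C@]2(C)CC1 | intermediate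
12 | trans-fused 3β-hydroxy-3α-isopropyl-8aβ-methyloctahydroazulen-4(1H)-one (3a-H α) | C1CC(=O)[C@@H]2[C@@](C)(CC1)CC[C@@]2(O)C(C)C | intermediate
13 | 3β-hydroxy-3α-isopropyl-8aβ-methyl-2,3,3a,7,8,8a-hexahydroazulen-4(1H)-one | C1=CC(=O)[C@@H]2[C@@](C)(CC1)CC[C@@]2(O)C(C)C | intermediate
14 | 3β-hydroxy-3α-isopropyl-6,8aβ-dimethyloctahydroazulen-4(1H)-one (C6 epimers) | CC1CC(=O)[C@@H]2[C@@](C)(CC1)CC[C@@]2(O)C(C)C | intermediate
15 | 3β-hydroxy-3α-isopropyl-6,8aβ-dimethyl-2,3,3a,7,8,8a-hexahydroazulen-4(1H)-one | CC1=CC(=O)[C@@H]2[C@@](C)(CC1)CC[C@@]2(O)C(C)C | intermediate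
16 | 3α-isopropyl-6,8aβ-dimethyl-1,2,3,3a,4,7,8,8a-octahydroazulene-3β,4α-diol | CC1=C[C@H](O)[C@@H]2[C@@](C)(CC1)CC[C@@]2(O)C(C)C | intermediate
17 | 4-acetoxybenzoyl chloride | CC(=O)Oc1ccc(cc1)C(Cl)=O | starting material
18 | 4α-O-(4-acetoxybenzoyl) ester of 16 | CC1=C[C@H](OC(=O)c2ccc(OC(C)=O)cc2)[C@@H]2[C@@](C)(CC1)CC[C@@]2(O)C(C)C | intermediate
19 | 4α-O-(4-hydroxybenzoyl) ester of 16 | CC1=C[C@H](OC(=O)c2ccc(O)cc2)[C@@H]2[C@@](C)(CC1)CC[C@@]2(O)C(C)C | target

**Totals**
Total step count: 13. Longest linear sequence: 13 steps (steps 1–13, from Weinreb amide 1 through enone 2 to the target). 2-Methylcyclohexanone 3 and amine 4 enter at step 2, and acid chloride 17 enters at step 12.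

**Steps most likely to fail**

1. Step 7. What may go wrong: migration of the ring-A methylene C3 (driven by the C2 oxygen) competing with migration of the quaternary carbon, or retro-aldol/epimerisation of the product on the metal.
Fallback (from 8, back at 12): the C2 oxygen is capped before the shift. Ketol 8 is silylated with 1-(trimethylsilyl)imidazole to the 8a-O-TMS ketol F1. Addition of i-PrMgCl/CeCl3 gives the 2β-ol F2, and TESOTf/2,6-lutidine gives the 2-O-TES 8a-O-TMS bis-silyl ether F3. K2CO3/MeOH at 0 °C removes only the TMS group to give the 8a-ol F4. Hydrogenolysis (H2, Pd/C) gives the 1β,8aβ-diol F5 and MsCl/Et3N the 1β-mesylate F6. In F6 only the C8a hydroxyl is free, so Et2AlCl can bring about only the wanted shift, to the 3-O-TES hydroazulenone F7. HF·pyridine in THF then releases 12.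

2. Step 3. What may go wrong: aldol closure through the ring-ketone enolate onto the side-chain carbonyl (bridged ketol), dehydration of the ketol, or incomplete equilibration at C1.
Fallback (from 5, back at 10): the ring is closed without the oxygen substituent and C1 is oxygenated afterwards. Ketimine 5 is treated with methyl vinyl ketone to give the adduct ketimine F8, and aqueous acetic acid hydrolyses it to (S)-2-methyl-2-(3-oxobutyl)cyclohexan-1-one F9. NaOEt/EtOH at −10 °C closes the cis-fused ketol 8aβ-hydroxy-4aβ-methyldecalin-2-one F10. TMSOTf/Et3N gives the 8a-O-TMS Δ1-silyl enol ether F11; a cis-fused 2-decalone should enolise toward the ring-fusion side. Rubottom oxidation (mCPBA, then citric acid/MeOH, with brief base equilibration to the equatorial alcohol) gives 1β,8aβ-dihydroxy-4aβ-methyldecalin-2-one F12. Excess i-PrMgCl/CeCl3 then adds as in step 4 and gives triol 10.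

3. Step 4. What may go wrong: β-hydride reduction, enolisation or retro-aldol of the hindered β-alkoxido ketone in place of carbonyl addition.
Fallback (from 8, back at 10): a nucleophile without β-hydrogens is used. Isopropenylmagnesium bromide/CeCl3 adds to 8 to give the 2α-isopropenyl-2β,8aβ-diol F13. One hydrogenation (H2, Pd/C, EtOH) saturates the alkene and removes the benzyl group to give triol 10.

**Further compounds**
F1 | step 7 | 1β-(benzyloxy)-4aβ-methyl-8aβ-(trimethylsilyloxy)decalin-2-one | C1C[C@]2(O[Si](C)(C)C)[C@@H](OCc3ccccc3)C(=O)CC[C@]2(C)CC1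
F2 | step 7 | 1β-(benzyloxy)-2α-isopropyl-4aβ-methyl-8aβ-(trimethylsilyloxy)decalin-2β-ol | C1C[C@]2(O[Si](C)(C)C)[C@@H](OCc3ccccc3)[C@](O)(C(C)C)CC[C@]2(C)CC1
F3 | step 7 | 2-O-TES 8a-O-TMS bis-silyl ether of 9 | C1C[C@]2(O[Si](C)(C)C)[C@@H](OCc3ccccc3)[C@](O[Si](CC)(CC)CC)(C(C)C)CC[C@]2(C)CC1
F4 | step 7 | 1β-(benzyloxy)-2α-isopropyl-4aβ-methyl-2β-(triethylsilyloxy)decalin-8aβ-ol | C1C[C@]2(O)[C@@H](OCc3ccccc3)[C@](O[Si](CC)(CC)CC)(C(C)C)CC[C@]2(C)CC1
F5 | step 7 | 2α-isopropyl-4aβ-methyl-2β-(triethylsilyloxy)decalin-1β,8aβ-diol | C1C[C@]2(O)[C@@H](O)[C@](O[Si](CC)(CC)CC)(C(C)C)CC[C@]2(C)CC1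
F6 | step 7 | 8aβ-hydroxy-2α-isopropyl-4aβ-methyl-2β-(triethylsilyloxy)decalin-1β-yl methanesulfonate | C1C[C@]2(O)[C@@H](OS(C)(=O)=O)[C@](O[Si](CC)(CC)CC)(C(C)C)CC[C@]2(C)CC1
F7 | step 7 | 3-O-TES ether of 12 | C1CC(=O)[C@@H]2[C@@](C)(CC1)CC[C@@]2(O[Si](CC)(CC)CC)C(C)C
F8 | step 3 | adduct ketimine from 5 and methyl vinyl ketone | CC(=O)CC[C@]1(C)CCCCC1=N[C@H](C)c1ccccc1
F9 | step 3 | (S)-2-methyl-2-(3-oxobutyl)cyclohexan-1-one | CC(=O)CC[C@]1(C)CCCCC1=O
F10 | step 3 | 8aβ-hydroxy-4aβ-methyldecalin-2-one (cis-fused) | C1C[C@]2(O)CC(=O)CC[C@]2(C)CC1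
F11 | step 3 | 8a-O-TMS Δ1-trimethylsilyl enol ether of F10 | C1C[C@]2(O[Si](C)(C)C)C=C(O[Si](C)(C)C)CC[C@]2(C)CC1
F12 | step 3 | 1β,8aβ-dihydroxy-4aβ-methyldecalin-2-one | C1C[C@]2(O)[C@@H](O)C(=O)CC[C@]2(C)CC1
F13 | step 4 | 1β-(benzyloxy)-2α-isopropenyl-4aβ-methyldecalin-2β,8aβ-diol | C1C[C@]2(O)[C@@H](OCc3ccccc3)[C@](O)(C(C)=C)CC[C@]2(C)CC1
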